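# Proposed synthesis of CNP0110425.0 by twofold carbene–alkyne–CO benzannulation of heptadeca-1,16-diyne

## Analysis of the target

The target is a symmetric dimer: two identical, fully substituted 1,4-benzoquinone rings joined by an unbranched chain of thirteen CH2 groups. With the carbonyls of each ring numbered C1 and C4, C2 carries a hydroxyl, C3 the chain, C5 a methoxy and C6 a methyl group. There is no stereocenter and no double bond of defined geometry, so the problem is one of constitution. Four different substituents must stand in a fixed order round each ring, and the two oxygens at C2 and C5, para to each other, must end up different (free OH against OCH3). The 2-hydroxyquinone is a vinylogous acid, acidic and easily over-oxidized. The 5-methoxyquinone is a vinylogous ester that hydroxide or amines can cleave, and quinones do not survive organometallic reagents, so these groups are best unveiled late. The tether is inert and gives no handle, and every ring operation must succeed at both ends of one molecule. The strategy rests on the contiguous ring atoms C3 and C2, which map onto the substituted and the unsubstituted carbon of a terminal alkyne. The neighbouring carbonyl carbon C4 maps onto carbon monoxide, and C1, C6 (with its methyl) and C5 (with its methoxy) map onto the carbene carbon and the two alkene carbons of an alkenyl carbene. A 4-methoxyphenol of the right substitution is then one oxidation and one hydroxylation away from each quinone ring.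

## Retrosynthetic reasoning

**17 ⇒ 14 (through 16 and 15).** The C2–O bond of the hydroxyl in each ring is cut first. In bisquinone 14 this carbon is the only ring carbon bearing hydrogen, so reintroducing the oxygen needs no regiocontrol, and the sensitive hydroxyquinone appears only in the last step. The forward sequence must add an oxygen nucleophile to the quinone at that CH, which reduces the ring to the aromatic level (hexaacetate 15). It must then free the three oxygens of each ring (hexaphenol 16) and reoxidize without touching the C5 methoxy group.

**14 ⇒ 13.** The two carbonyls of each quinone are traced to a phenol oxygen and a methoxy group para to it, that is, to the 4-methoxyphenol rings of 13. This is a change of oxidation state that costs one O–CH3 bond per ring. It is placed here because a para-methoxyphenol is what the ring-forming step delivers. The second methoxy group of each ring of 13 is ortho to the phenol and remains as the C5 methoxy of the quinone. The forward reaction must oxidize the para pair in preference to the ortho pair.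

**13 ⇒ 5 + 11.** Three C–C bonds are cut in each aromatic ring:
- between the chain-bearing carbon and the phenol carbon;
- between the phenol carbon and the neighbouring methoxy-bearing carbon;
- between the ring CH and the carbon bearing the para methoxy group.

These cuts divide each ring into a two-carbon piece (a terminus of diyne 5), a one-carbon piece (a carbonyl ligand of 11) and a three-carbon piece (the carbene ligand of 11, which already carries the methyl and both methoxy groups). Both rings are then built in one step from an acyclic diyne, without any aromatic starting material or arene–tether coupling, and the order of substituents follows from the mechanism. The forward reaction must insert each alkyne terminus with the chain next to the carbonyl-derived carbon, must incorporate the carbonyl ligand, and must do so at both ends.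

**5 ⇒ 3 ⇒ 2 ⇒ 1.** Each terminal alkyne is cut at its triple bond: the outer carbon comes from diazophosphonate 4, the inner one is an aldehyde carbon of dialdehyde 3. The thirteen CH2 groups of the tether are thus already present in 3 and, through diol 2, in the fifteen-carbon diacid 1. The two carboxyl carbons of 1 become the two ring carbons C3. Only end-group chemistry is needed.

**11 ⇒ 9 + 8; 9 ⇒ 7 ⇒ 6.** The bond between the carbene carbon and the alkene, and the O–CH3 bond at the carbene carbon, are cut. Alkenyllithium 9 adds to a carbonyl ligand of 8 to give acylchromate 10, which is methylated on oxygen. 9 comes from bromide 7 by halogen–lithium exchange with retention. 7 comes from acetal 6 by loss of one methoxy group together with the neighbouring hydrogen. Lithium must be cis to the methoxy group in 9: that isomer is held by internal O–Li coordination and cannot lose the methoxy group by anti elimination.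

## Alternatives that were turned down

**Alternative 1:** The tether is cut at the two C–C bonds flanking its central carbon, C7. That carbon comes from tosylmethyl isocyanide A3 and each half from the arm 5-(6-iodohexyl)-1,3-dimethoxy-2-methylbenzene A2.
- Forward key step: A3 is deprotonated and alkylated twice in one flask by A2 (hydride base, dipolar aprotic medium), giving 1,13-bis(3,5-dimethoxy-4-methylphenyl)-7-isocyano-7-tosyltridecane A1. No ring is formed.
- For: the bond formation is SN2 displacement at a primary iodide by a stabilized carbanion, and both arms are the same compound. On certainty of the key step this plan is stronger than the chosen one.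
- Against: the central carbon arrives with an isocyano and a sulfonyl group that must be removed reductively. A2 needs several steps of its own. The rings enter as 2-methylresorcinol dimethyl ethers, well below the oxidation level of the target.
- Remaining ring chemistry: one of two equivalent methoxy groups per ring must be cleaved (a statistical problem over four such groups), followed by para-oxidation to the level of 14 and the same hydroxylation as in the chosen route.
- Comparison: the chosen strategy forms the rings with the two methoxy oxygens already distinguished by position, brings in one further oxygen with CO in the same step, and has a shorter path from ring formation to target.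

**Alternative 2:** The tether is cut at two CH2–CH2 bonds (C2–C3 and C11–C12), giving a nine-carbon middle piece from undecanedioic acid and two 2-arylethyl pieces from a 3-arylpropanoic acid.
- Forward key step: constant-current electrolysis with a divalent nickel catalyst and a terpyridine ligand (carbon cathode, sacrificial magnesium anode) couples an excess of 1,3-dioxoisoindolin-2-yl 3-(3,5-dimethoxy-4-methylphenyl)propanoate A5 with bis(1,3-dioxoisoindolin-2-yl) undecanedioate A6. The activated esters are taken here to be N-acyloxyphthalimides. Four CO2 are lost and the product is 1,13-bis(3,5-dimethoxy-4-methylphenyl)tridecane A4.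
- For: both partners come from carboxylic acids, the tether arrives bare, and the whole carbon skeleton is assembled in one step. On step count to the skeleton it beats the chosen route.
- Against: two unactivated primary alkyl fragments must be cross-coupled, so hetero-coupling competes with dimerization of A5 and oligomerization of the bifunctional A6. Each molecule of A4 needs two hetero-couplings. The non-polar product must be separated from homologues of nearly the same polarity.
- Remaining ring chemistry: A4 faces the same desymmetrizing demethylation, oxidation to 14 and hydroxylation as in alternative 1.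
- Comparison: the chosen strategy replaces a statistical selectivity by one built into the mechanism (alkyne regiochemistry) and delivers rings at a higher oxidation level.

**Alternative 3:** Each ring is cut at the bond between the chain-bearing carbon and its ring neighbour (Michael bond) and at the bond between a ring carbonyl carbon and the methyl-bearing carbon (Claisen bond). This leads to dimethyl malonate A9 and the bis(ethyl enone) (4E,19E)-tricosa-4,19-diene-3,21-dione A8, available by olefination of dialdehyde 3.
- Forward key step: methoxide in methanol adds A9 to both enones of A8 and closes each ring by Claisen condensation. The product is dimethyl 6,6'-(tridecane-1,13-diyl)bis(3-methyl-2,4-dioxocyclohexane-1-carboxylate) A7, a mixture of stereoisomers and enol tautomers.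
- For: it also builds both rings from an acyclic chain, with cheap reagents, no metal carbonyl and classical carbonyl chemistry. The methyl group and the 1,3-dioxygen pattern are set in the ring-forming step. On robustness and cost of the key step it is the stronger plan.
- Against: the ring is formed at the cyclohexane-1,3-dione level. It must be decarboxylated and dehydrogenated to a 5-alkyl-2-methylresorcinol, whose two equivalent hydroxyls must then be told apart on both rings before para-oxidation to 14 and the final hydroxylation. The stereoisomer mixture A7 is awkward to purify.
- Comparison: the chosen benzannulation closes the ring directly at the aromatic level, with the chain-side oxygen in place and the two oxygens flanking the methyl group already distinct. Only one oxidation-state change and one hydroxylation remain.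

Key step: step 6

## Route

Remark on the chemistry: in 7, 10 and 11 the methoxy group is cis to Br, to the acyl carbon and to the carbene carbon respectively (Z in each case). The same spatial arrangement in 9 is E by the sequence rules, because CH3 outranks Li. The η6-bound Cr(CO)3 groups of 12 cannot be drawn with valence bonds and are written as separate components in its SMILES.

Step 1
Reactants: 1 pentadecanedioic acid
Product: 2 pentadecane-1,15-diol
Conditions: BH3·SMe2, THF, 0 °C → reflux; MeOH, then H2O
Reagents that add atoms: none
Why: Borane reduction of a carboxylic acid proceeds through acyloxyboranes to the primary alcohol and stays homogeneous with a long-chain diacid; 1 has no other reactive group.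

Step 2
Reactants: 2 pentadecane-1,15-diol
Product: 3 pentadecanedial
Conditions: TEMPO (cat.), PhI(OAc)2, CH2Cl2, rt
Reagents that add atoms: none
Why: Oxoammonium-mediated oxidation of primary alcohols stops at the aldehyde in the absence of water; the dialdehyde should be used crude because long-chain dialdehydes oligomerize and air-oxidize on standing.

Step 3
Reactants: 3 pentadecanedial; 4 dimethyl (1-diazo-2-oxopropyl)phosphonate
Product: 5 heptadeca-1,16-diyne
Conditions: 4 (2.6 equiv), K2CO3, MeOH/THF, 0 °C → rt
Reagents that add atoms: 4 dimethyl (1-diazo-2-oxopropyl)phosphonate, COP(=O)(OC)C(=[N+]=[N-])C(C)=O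
Why: Ohira–Bestmann homologation: methanolysis of the acetyl group of 4 gives the diazomethylphosphonate anion, which adds to each aldehyde, loses dimethyl phosphate and N2, and the alkylidene carbene rearranges by 1,2-hydrogen shift to the terminal alkyne; the mild base tolerates enolizable aldehydes.

Step 4
Reactants: 6 2-bromo-1,1-dimethoxypropane
Product: 7 (Z)-2-bromo-1-methoxyprop-1-ene
Conditions: TMSOTf, iPr2NEt, CH2Cl2, −20 °C → rt; fractional distillation
Reagents that add atoms: none
Why: Acetal-to-enol-ether elimination: the silyl triflate ionizes the acetal to an oxocarbenium ion and the hindered amine removes the adjacent proton, which the bromine acidifies; both geometrical isomers are expected, and the isomer with Br cis to OCH3 is to be collected by distillation.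

Step 5
Reactants: 7 (Z)-2-bromo-1-methoxyprop-1-ene; 8 hexacarbonylchromium Cr(CO)6
Product: 11 pentacarbonyl[(Z)-1,3-dimethoxy-2-methylprop-2-en-1-ylidene]chromium, via (E)-(1-methoxyprop-1-en-2-yl)lithium 9 (not isolated), via lithium acylpentacarbonylchromate 10 (not isolated)
Conditions: t-BuLi (2 equiv), Et2O, −78 °C; Cr(CO)6, THF, −78 → 0 °C; solvent exchange; Me3OBF4, CH2Cl2, 0 °C
Reagents that add atoms: 8 hexacarbonylchromium, O=C=[Cr](=C=O)(=C=O)(=C=O)(=C=O)=C=O; trimethyloxonium tetrafluoroborate, C[O+](C)C.F[B-](F)(F)F
Why: Fischer carbene synthesis: bromine–lithium exchange occurs with retention (the second equivalent of t-BuLi destroys t-BuBr) and gives a lithium reagent held by cis O–Li coordination; it adds to a CO ligand of Cr(CO)6, and the hard oxonium salt methylates the acylchromate on oxygen.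

Step 6
Reactants: 5 heptadeca-1,16-diyne; 11 pentacarbonyl[(Z)-1,3-dimethoxy-2-methylprop-2-en-1-ylidene]chromium
Product: 13 6,6'-(tridecane-1,13-diyl)bis(2,4-dimethoxy-3-methylphenol), via bis(tricarbonylchromium) arene complex 12 (not isolated)
Conditions: 11 (2.4 equiv), THF (degassed), 50 °C, Ar; then air, Et2O, rt
Reagents that add atoms: none
Why: Thermal loss of one CO from 11 (the cis methoxy oxygen can hold the vacant site) lets a terminus of 5 coordinate and insert into the Cr=C bond, giving a vinylcarbene with the CH2-bearing alkyne carbon next to chromium; migration of a CO ligand to that carbon gives a chromium-bound dienylketene. Each ring closes by 6π electrocyclization between the ketene carbon and the methoxy-bearing alkene terminus, and tautomerization of the cyclohexadienone gives the Cr(CO)3-bound 4-methoxyphenol 12, which air releases as 13. The closest known reaction is the Dötz benzannulation of alkenyl(methoxy)carbene pentacarbonylchromium complexes (zerovalent chromium) with terminal alkynes. No stereocenter is formed, and the alkene geometry of 11 is lost because that carbon becomes aromatic. The step needs regioselective insertion with the chain next to the CO-derived carbon, which the size difference between H and CH2 at the two alkyne carbons secures, and it needs CO insertion to outrun direct cyclization of the vinylcarbene, for which an alkenyl complex in THF is the favourable case. The two termini lie thirteen CH2 groups apart and should react independently, and the excess of 11 keeps a second alkyne from inserting at the same chromium.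

Step 7
Reactants: 13 6,6'-(tridecane-1,13-diyl)bis(2,4-dimethoxy-3-methylphenol)
Product: 14 5,5'-(tridecane-1,13-diyl)bis(3-methoxy-2-methylcyclohexa-2,5-diene-1,4-dione)
Conditions: (NH4)2Ce(NO3)6, MeCN/THF/H2O, 0 °C
Reagents that add atoms: water, O
Why: Oxidative demethylation: tetravalent cerium removes two electrons from each 4-methoxyphenol, water adds at the methoxy-bearing para carbon and methanol is lost to give the para-quinone; the ortho methoxy group is not para to the phenol and remains as a vinylogous ester.

Step 8
Reactants: 14 5,5'-(tridecane-1,13-diyl)bis(3-methoxy-2-methylcyclohexa-2,5-diene-1,4-dione)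
Product: 15 1,13-bis(2,3,6-triacetoxy-5-methoxy-4-methylphenyl)tridecane
Conditions: Ac2O, H2SO4 (cat.), 0 °C → rt
Reagents that add atoms: acetic anhydride, CC(=O)OC(C)=O
Why: Thiele–Winter acetoxylation: the acid-activated quinone takes up acetate by conjugate addition at its only unsubstituted ring carbon, which is β to the carbonyl that the methoxy group does not deactivate, and the resulting hydroquinone is acetylated; the fully substituted product cannot react further.

Step 9
Reactants: 15 1,13-bis(2,3,6-triacetoxy-5-methoxy-4-methylphenyl)tridecane
Product: 17 3,3'-(tridecane-1,13-diyl)bis(2-hydroxy-5-methoxy-6-methylcyclohexa-2,5-diene-1,4-dione), via hexaphenol 16 (not isolated)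
Conditions: HCl, MeOH (degassed), N2, 50 °C; evaporate; Et2O/aq. phosphate buffer (pH 7), air, rt
Reagents that add atoms: none
Why: Acid-catalysed transesterification removes the six acetyl groups under nitrogen without touching the aryl methyl ethers, and the 1,2,4-trihydroxyarene rings are then autoxidized at neutral pH; the para oxygens become the carbonyls and the third oxygen stays as OH, the stable 2-hydroxy-1,4-quinone tautomer.

## Compound list

1 | pentadecanedioic acid | OC(=O)CCCCCCCCCCCCCC(=O)O | starting material
2 | pentadecane-1,15-diol | OCCCCCCCCCCCCCCCO | intermediate
3 | pentadecanedial | O=CCCCCCCCCCCCCCC=O | intermediate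
4 | dimethyl (1-diazo-2-oxopropyl)phosphonate | COP(=O)(OC)C(=[N+]=[N-])C(C)=O | starting material
5 | heptadeca-1,16-diyne | C#CCCCCCCCCCCCCCC#C | intermediate
6 | 2-bromo-1,1-dimethoxypropane | COC(OC)C(C)Br | starting material
7 | (Z)-2-bromo-1-methoxyprop-1-ene (Br cis to OCH3) | CO/C=C(/C)Br | intermediate
8 | hexacarbonylchromium Cr(CO)6 | O=C=[Cr](=C=O)(=C=O)(=C=O)(=C=O)=C=O | starting material
9 | (E)-(1-methoxyprop-1-en-2-yl)lithium (Li cis to OCH3) | CO/C=C(/C)[Li] | intermediate (not isolated)
10 | lithium pentacarbonyl[(Z)-3-methoxy-2-methyl-1-oxidoprop-2-en-1-ylidene]chromate | CO/C=C(/C)C([O-])=[Cr](=C=O)(=C=O)(=C=O)(=C=O)=C=O.[Li+] | intermediate (not isolated)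
11 | pentacarbonyl[(Z)-1,3-dimethoxy-2-methylprop-2-en-1-ylidene]chromium | CO/C=C(/C)C(OC)=[Cr](=C=O)(=C=O)(=C=O)(=C=O)=C=O | intermediate
12 | bis(η6-tricarbonylchromium) complex of 6,6'-(tridecane-1,13-diyl)bis(2,4-dimethoxy-3-methylphenol), one Cr(CO)3 on each arene | COc1c(C)c(OC)cc(CCCCCCCCCCCCCc2cc(OC)c(C)c(OC)c2O)c1O.O=C=[Cr](=C=O)=C=O.O=C=[Cr](=C=O)=C=O | intermediate (not isolated)
13 | 6,6'-(tridecane-1,13-diyl)bis(2,4-dimethoxy-3-methylphenol) | COc1c(C)c(OC)cc(CCCCCCCCCCCCCc2cc(OC)c(C)c(OC)c2O)c1O | intermediate
14 | 5,5'-(tridecane-1,13-diyl)bis(3-methoxy-2-methylcyclohexa-2,5-diene-1,4-dione) | COC1=C(C)C(=O)C=C(CCCCCCCCCCCCCC2=CC(=O)C(C)=C(OC)C2=O)C1=O | intermediate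
15 | 1,13-bis(2,3,6-triacetoxy-5-methoxy-4-methylphenyl)tridecane | COc1c(C)c(OC(C)=O)c(OC(C)=O)c(CCCCCCCCCCCCCc2c(OC(C)=O)c(OC(C)=O)c(C)c(OC)c2OC(C)=O)c1OC(C)=O | intermediate
16 | 1,13-bis(2,3,6-trihydroxy-5-methoxy-4-methylphenyl)tridecane | COc1c(C)c(O)c(O)c(CCCCCCCCCCCCCc2c(O)c(O)c(C)c(OC)c2O)c1O | intermediate (not isolated)
17 | 3,3'-(tridecane-1,13-diyl)bis(2-hydroxy-5-methoxy-6-methylcyclohexa-2,5-diene-1,4-dione) | COC1=C(C)C(=O)C(O)=C(CCCCCCCCCCCCCC2=C(O)C(=O)C(C)=C(OC)C2=O)C1=O | target

## Step count and least certain steps

Total step count: 9. Longest linear sequence: 7 steps (1, 2, 3, 6, 7, 8, 9); the carbene branch (steps 4 and 5) joins at step 6.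

**Step 6 (key step).** The most likely failure is diversion of the vinylcarbene intermediate into five-membered-ring formation without CO insertion, because the donor methoxy group on the alkene terminus makes the chromium centre more electron-rich and slows CO migration. A second failure is incomplete reaction at the second alkyne terminus, which would leave mono-annulated material. The fallback keeps the benzannulation but takes the donor group out of the carbene and introduces the ring oxygen afterwards. It sets out from 5 and 8.
- 2-Bromopropene is converted as in step 5 (t-BuLi; 8; Me3OBF4) into pentacarbonyl[methoxy(prop-1-en-2-yl)methylidene]chromium F1, an alkenyl carbene of the best-behaved class.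
- Heating F1 with 5 in THF and releasing the product in air should give 2,2'-(tridecane-1,13-diyl)bis(4-methoxy-5-methylphenol) F2.
- The only free position ortho to each phenol is formylated (MgCl2, Et3N, paraformaldehyde, MeCN, reflux; Casnati–Skattebøl formylation) to 3,3'-(tridecane-1,13-diyl)bis(2-hydroxy-5-methoxy-6-methylbenzaldehyde) F3.
- Dakin oxidation (H2O2, NaOH, N2) gives 6,6'-(tridecane-1,13-diyl)bis(4-methoxy-3-methylbenzene-1,2-diol) F4.
- Immediate methylation (MeI, K2CO3, acetone) gives 1,13-bis(2,3,5-trimethoxy-4-methylphenyl)tridecane F5.
- Oxidation of F5 with (NH4)2Ce(NO3)6 under the conditions of step 7 converts the para-dimethoxy pair of each ring into the quinone, and the route is rejoined at 14.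

**Step 5.** The most likely failure is β-elimination of lithium methoxide from 9 before it has added to the sparingly soluble Cr(CO)6. The step also consumes only the Z isomer of 7, so poor geometric control in step 4 limits the supply. The fallback inverts the polarity of acylchromate formation and avoids both 7 and 9. It sets out from 8.
- 8 is reduced with C8K in THF to dipotassium pentacarbonylchromate K2Cr(CO)5 F8.
- Commercial methyl (E)-3-methoxy-2-methylprop-2-enoate is saponified (LiOH, THF/H2O) to (E)-3-methoxy-2-methylprop-2-enoic acid F6.
- F6 is converted with (COCl)2 and catalytic DMF into (E)-3-methoxy-2-methylprop-2-enoyl chloride F7.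
- Acylation of F8 by F7 at −78 °C gives potassium pentacarbonyl[(E)-3-methoxy-2-methyl-1-oxidoprop-2-en-1-ylidene]chromate F9.
- Me3OBF4 methylates F9 to pentacarbonyl[(E)-1,3-dimethoxy-2-methylprop-2-en-1-ylidene]chromium F10.
- F10 is the geometrical isomer of 11 and leads to the same arene, since the alkene geometry is lost in the ring closure. Used with 5 under the conditions of step 6, it rejoins the route at 13.

**Step 8.** The most likely failure is slow or incomplete acetoxylation, because each quinone ring is trisubstituted and carries a donor methoxy group. Forcing it with stronger acid invites exchange of the vinylogous-ester methoxy group. The fallback replaces acid-mediated acetate addition by nucleophilic epoxidation and sets out from 14.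
- t-BuOOH with DBU in CH2Cl2 at 0 °C should epoxidize the less substituted, more electrophilic ring double bond of each quinone. The product is 1,1'-(tridecane-1,13-diyl)bis(3-methoxy-4-methyl-7-oxabicyclo[4.1.0]hept-3-ene-2,5-dione) F11, a mixture of stereoisomers.
- Treatment with H2SO4 on silica isomerizes each epoxide by enolization and ring opening to the hydroxyquinone. The route is rejoined at 17 and step 9 is bypassed.

**Step 9.** The most likely failures are three:
- loss or exchange of the quinone methoxy group once the hydroxyquinone is present;
- methyl ether formation at the new hydroxyl if air enters during the acidic methanolysis;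
- over-oxidation by the peroxide generated during autoxidation.

The fallback sets out from 15 and avoids both solvolysis and dioxygen. The six acetates are cleaved reductively with LiAlH4 in THF under argon, and quenching with degassed dilute acid allows hexaphenol 16 to be isolated. Oxidation with Ag2O in Et2O, which generates no peroxide, comes back to the route at 17.

## Further compounds

F1 | step 6 | pentacarbonyl[methoxy(prop-1-en-2-yl)methylidene]chromium | C=C(C)C(OC)=[Cr](=C=O)(=C=O)(=C=O)(=C=O)=C=O
F2 | step 6 | 2,2'-(tridecane-1,13-diyl)bis(4-methoxy-5-methylphenol) | COc1cc(CCCCCCCCCCCCCc2cc(OC)c(C)cc2O)c(O)cc1C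
F3 | step 6 | 3,3'-(tridecane-1,13-diyl)bis(2-hydroxy-5-methoxy-6-methylbenzaldehyde) | COc1cc(CCCCCCCCCCCCCc2cc(OC)c(C)c(C=O)c2O)c(O)c(C=O)c1C
F4 | step 6 | 6,6'-(tridecane-1,13-diyl)bis(4-methoxy-3-methylbenzene-1,2-diol) | COc1cc(CCCCCCCCCCCCCc2cc(OC)c(C)c(O)c2O)c(O)c(O)c1C
F5 | step 6 | 1,13-bis(2,3,5-trimethoxy-4-methylphenyl)tridecane | COc1cc(CCCCCCCCCCCCCc2cc(OC)c(C)c(OC)c2OC)c(OC)c(OC)c1C
F6 | step 5 | (E)-3-methoxy-2-methylprop-2-enoic acid | CO/C=C(\C)C(O)=O
F7 | step 5 | (E)-3-methoxy-2-methylprop-2-enoyl chloride | CO/C=C(\C)C(Cl)=O
F8 | step 5 | dipotassium pentacarbonylchromate K2Cr(CO)5 | [K+].[K+].O=C=[Cr-2](=C=O)(=C=O)(=C=O)=C=O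
F9 | step 5 | potassium pentacarbonyl[(E)-3-methoxy-2-methyl-1-oxidoprop-2-en-1-ylidene]chromate | CO/C=C(\C)C([O-])=[Cr](=C=O)(=C=O)(=C=O)(=C=O)=C=O.[K+]
F10 | step 5 | pentacarbonyl[(E)-1,3-dimethoxy-2-methylprop-2-en-1-ylidene]chromium | CO/C=C(\C)C(OC)=[Cr](=C=O)(=C=O)(=C=O)(=C=O)=C=O
F11 | step 8 | 1,1'-(tridecane-1,13-diyl)bis(3-methoxy-4-methyl-7-oxabicyclo[4.1.0]hept-3-ene-2,5-dione), mixture of stereoisomers | COC1=C(C)C(=O)C2OC2(CCCCCCCCCCCCCC23OC2C(=O)C(C)=C(OC)C3=O)C1=O
F0 | step 9 | none | none
A1 | alternative 1 | 1,13-bis(3,5-dimethoxy-4-methylphenyl)-7-isocyano-7-(4-methylbenzenesulfonyl)tridecane | COc1cc(CCCCCCC(CCCCCCc2cc(OC)c(C)c(OC)c2)([N+]#[C-])S(=O)(=O)c2ccc(C)cc2)cc(OC)c1C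
A2 | alternative 1 | 5-(6-iodohexyl)-1,3-dimethoxy-2-methylbenzene | COc1cc(CCCCCCI)cc(OC)c1C
A3 | alternative 1 | tosylmethyl isocyanide | Cc1ccc(cc1)S(=O)(=O)C[N+]#[C-]
A4 | alternative 2 | 1,13-bis(3,5-dimethoxy-4-methylphenyl)tridecane | COc1cc(CCCCCCCCCCCCCc2cc(OC)c(C)c(OC)c2)cc(OC)c1C
A5 | alternative 2 | 1,3-dioxoisoindolin-2-yl 3-(3,5-dimethoxy-4-methylphenyl)propanoate | COc1cc(CCC(=O)ON2C(=O)c3ccccc3C2=O)cc(OC)c1C
A6 | alternative 2 | bis(1,3-dioxoisoindolin-2-yl) undecanedioate | O=C(CCCCCCCCCC(=O)ON1C(=O)c2ccccc2C1=O)ON1C(=O)c2ccccc2C1=O
A7 | alternative 3 | dimethyl 6,6'-(tridecane-1,13-diyl)bis(3-methyl-2,4-dioxocyclohexane-1-carboxylate), mixture of stereoisomers | CC1C(=O)CC(CCCCCCCCCCCCCC2CC(=O)C(C)C(=O)C2C(=O)OC)C(C(=O)OC)C1=O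
A8 | alternative 3 | (4E,19E)-tricosa-4,19-diene-3,21-dione | CCC(=O)/C=C/CCCCCCCCCCCCC/C=C/C(=O)CC
A9 | alternative 3 | dimethyl malonate | COC(=O)CC(=O)OC
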